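**Retrosynthetic overview**
1. Target 13 ⇐ pentabenzyl ether 12 (hydrogenolysis). 12 ⇐ flavanone–flavone 10 by saturating the C2=C3 bond of unit 1 (the 4-methoxyphenyl half): hydride to C2 under ligand control, kinetic proton to C3, which makes the 2,3-cis ring C of unit 1 last.
2. 10 ⇐ fluoro ketone 7 + aldehyde 8: one enantioselective aldol/SNAr annulation forms the C2''–C3'' bond and the O1''–C8a'' aryl ether bond, closing ring C of unit 2 (the 4-hydroxyphenyl half, 2'',3''-trans).
3. Enabling feature: in 7 the fluorine-bearing carbon of ring A of unit 2 (future C8a'') is ortho to the C4'' ketone and meta to both benzyloxy groups, so it accepts the C2'' alkoxide. The C3'' methylene between that ketone and C3 of the flavone is the only enolisable site, and unit 1 is carried as a flat, base-stable flavone.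
4. 7 ⇐ Pd-catalysed α-arylation of aryl methyl ketone 3 (from 5-fluororesorcinol 1) with 3-iodoflavone 6 (from acacetin 4).
5. Ring order: rings A and C of unit 1 (as flavone) and ring A of unit 2 come with the building blocks; ring C of unit 2 closes in step 6; ring C of unit 1 is reduced to the flavanone in step 7.

Key step: step 6

Assumption: the two chiral catalysts (cinchona-derived salt in step 6, bisphosphine in step 7) are used in the forms that give the configurations drawn; the salt is available as two pseudo-enantiomers and the bisphosphine as two enantiomers, the members of each pair giving opposite senses of induction.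

Step 1
Reactants: 1 5-fluorobenzene-1,3-diol
Product: 2 1-(2-fluoro-4,6-dihydroxyphenyl)ethan-1-one
Conditions: AcOH (1.5 equiv), BF3·OEt2 (solvent), 90 °C; then aq. NaOAc
Reagents that add atoms: acetic acid, CC(=O)O
Why: Friedel–Crafts (Nencki-type) C-acetylation of a resorcinol, which should occur para to one hydroxyl and ortho to the other (the position between the two hydroxyls is more hindered), as with resorcinol and orcinol.

Step 2
Reactants: 2 1-(2-fluoro-4,6-dihydroxyphenyl)ethan-1-one
Product: 3 1-[2,4-bis(benzyloxy)-6-fluorophenyl]ethan-1-one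
Conditions: BnBr (2.5 equiv), K2CO3, DMF, 70 °C
Reagents that add atoms: benzyl bromide, BrCc1ccccc1
Why: Williamson etherification; heating in DMF should also alkylate the hydrogen-bonded ortho hydroxyl, and carbonate does not displace the aryl fluoride under these conditions.

Step 3
Reactants: 4 acacetin [5,7-dihydroxy-2-(4-methoxyphenyl)-4H-chromen-4-one]
Product: 5 5,7-bis(benzyloxy)-2-(4-methoxyphenyl)-4H-chromen-4-one
Conditions: BnBr (3 equiv), K2CO3, DMF, 80 °C
Reagents that add atoms: benzyl bromide, BrCc1ccccc1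
Why: Williamson etherification of both phenols, the chelated 5-hydroxyl needing the higher temperature; the flavone ring is stable to carbonate.

Step 4
Reactants: 5 5,7-bis(benzyloxy)-2-(4-methoxyphenyl)-4H-chromen-4-one
Product: 6 5,7-bis(benzyloxy)-3-iodo-2-(4-methoxyphenyl)-4H-chromen-4-one
Conditions: LiN(i-Pr)2 (1.2 equiv), THF, −78 °C; then I2, −78 → −20 °C
Reagents that add atoms: iodine, [I][I]
Why: deprotonation of the flavone at C3 (the vinylic C–H next to the carbonyl, a known lithiation of flavones) followed by iodine quench should place the halogen at C3 and not on the electron-rich ring A, where an electrophilic iodination would go.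

Step 5
Reactants: 3 1-[2,4-bis(benzyloxy)-6-fluorophenyl]ethan-1-one; 6 5,7-bis(benzyloxy)-3-iodo-2-(4-methoxyphenyl)-4H-chromen-4-one
Product: 7 3-{2-[2,4-bis(benzyloxy)-6-fluorophenyl]-2-oxoethyl}-5,7-bis(benzyloxy)-2-(4-methoxyphenyl)-4H-chromen-4-one
Conditions: Pd2(dba)3 (2.5 mol %), Xantphos (6 mol %), K3PO4, toluene, 90 °C
Reagents that add atoms: none
Why: palladium-catalysed α-arylation of an aryl methyl ketone, in which zerovalent palladium inserts into the C3–I bond of the iodoflavone and reductive elimination from the palladium enolate forms the C3–CH2 bond; a second arylation is disfavoured because the product enolate is hindered.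

Step 6
Reactants: 7 3-{2-[2,4-bis(benzyloxy)-6-fluorophenyl]-2-oxoethyl}-5,7-bis(benzyloxy)-2-(4-methoxyphenyl)-4H-chromen-4-one; 8 4-(benzyloxy)benzaldehyde
Product: 10 (2R,3S)-5,7-bis(benzyloxy)-2-[4-(benzyloxy)phenyl]-3-[5,7-bis(benzyloxy)-2-(4-methoxyphenyl)-4-oxo-4H-chromen-3-yl]-2,3-dihydro-4H-chromen-4-one, via anti-aldolate 9 (not isolated)
Conditions: 8 (1.5 equiv), O-allyl-N-(9-anthracenylmethyl)cinchoninium or -cinchonidinium bromide (10 mol %, the pseudo-enantiomer that gives (2R,3S)-10), Cs2CO3 (1.5 equiv), 4 Å molecular sieves, toluene, 0 → 25 °C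
Reagents that add atoms: none
Why: Proposed new method: under solid–liquid phase transfer the chiral ammonium enolate of 7 adds reversibly to 8, and the alkoxide oxygen of anti-aldolate 9 attacks the fluorine-bearing ring carbon ortho to the C4'' ketone, giving an anionic σ-adduct that expels fluoride. The closest known reaction types are intramolecular SNAr etherification of 2-fluoroaryl ketones (chromone and xanthone syntheses), the base-mediated aldol/oxa-Michael route to flavanones, and aldol and SNAr reactions directed by chiral quaternary ammonium cations; their union in one enantioselective annulation is the new element. Ring C of unit 2 closes by 6-exo-trig addition–elimination, the oxygen on C2'' bonding to C8a''. The aldol step is reversible and the ether formation is not, so all aldolates should drain through the chair-like transition state that keeps the 2''-aryl and 3''-flavonyl groups equatorial, which sets C3'' trans to C2''; the chiral cation paired with the alkoxide in that same step is meant to select (2''R,3''S). The step needs attack at C–F and not at the ortho C–OBn carbon (secured by the better leaving group and by both benzyloxy groups being meta to fluorine), a single enolate (7 has one acidic CH2), and a product that does not reopen (its hindered C3'' methine should be deprotonated far more slowly by solid Cs2CO3 than the CH2 of 7).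

Step 7
Reactants: 10 (2R,3S)-flavanone–flavone from step 6
Product: 12 (2S,3S,2''R,3''S)-5,7,5'',7'',4'''-pentakis(benzyloxy)-4'-methoxy-3,3''-biflavanone, via enol silane 11 (not isolated)
Conditions: Cu(OAc)2 (5 mol %), DTBM-SEGPHOS (5.5 mol %) of the handedness that delivers the (2S) product 12, (EtO)2MeSiH (2 equiv), toluene, 25 °C; then AcOH, THF–H2O, −20 °C
Reagents that add atoms: none
Why: copper hydride-catalysed asymmetric conjugate reduction, a reaction type known for chromones and β,β-disubstituted enones: the phosphine-bound Cu–H should deliver hydride to C2 of the flavone on the face chosen by the ligand (unit 2 keeps its C3''–H in the flavone plane and biases the two faces little), setting C2 as S, and enol silane 11 is then protonated at C3 anti to the pseudoaxial 2-aryl group, which leaves the unit 2 substituent cis to that aryl group (3S), while the hindered C4'' ketone is hydrosilylated much more slowly.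

Step 8
Reactants: 12 (2S,3S,2''R,3''S)-5,7,5'',7'',4'''-pentakis(benzyloxy)-4'-methoxy-3,3''-biflavanone
Product: 13 (2S,3S,2''R,3''S)-5,7,5'',7'',4'''-pentahydroxy-4'-methoxy-3,3''-biflavanone (CNP0196568.4)
Conditions: H2 (1 atm), Pd/C (10 wt%), EtOAc–MeOH, 25 °C
Reagents that add atoms: none
Why: hydrogenolysis of the five O-benzyl groups under neutral conditions should leave the aryl methyl ether, both ketones and the epimerisable C3 and C3'' centres untouched; no stereocentre is formed.

**Compound list**
1 | 5-fluorobenzene-1,3-diol (5-fluororesorcinol) | Oc1cc(O)cc(F)c1 | starting material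
2 | 1-(2-fluoro-4,6-dihydroxyphenyl)ethan-1-one | CC(=O)c1c(O)cc(O)cc1F | intermediate
3 | 1-[2,4-bis(benzyloxy)-6-fluorophenyl]ethan-1-one | CC(=O)c1c(F)cc(OCc2ccccc2)cc1OCc1ccccc1 | intermediate
4 | acacetin, 5,7-dihydroxy-2-(4-methoxyphenyl)-4H-chromen-4-one | COc1ccc(cc1)-c1cc(=O)c2c(O)cc(O)cc2o1 | starting material
5 | 5,7-bis(benzyloxy)-2-(4-methoxyphenyl)-4H-chromen-4-one | COc1ccc(cc1)-c1cc(=O)c2c(OCc3ccccc3)cc(OCc3ccccc3)cc2o1 | intermediate
6 | 5,7-bis(benzyloxy)-3-iodo-2-(4-methoxyphenyl)-4H-chromen-4-one | COc1ccc(cc1)-c1oc2cc(OCc3ccccc3)cc(OCc3ccccc3)c2c(=O)c1I | intermediate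
7 | 3-{2-[2,4-bis(benzyloxy)-6-fluorophenyl]-2-oxoethyl}-5,7-bis(benzyloxy)-2-(4-methoxyphenyl)-4H-chromen-4-one | O=C(Cc1c(-c2ccc(OC)cc2)oc2cc(OCc3ccccc3)cc(OCc3ccccc3)c2c1=O)c1c(F)cc(OCc2ccccc2)cc1OCc1ccccc1 | intermediate
8 | 4-(benzyloxy)benzaldehyde | O=Cc1ccc(OCc2ccccc2)cc1 | starting material
9 | anti-aldolate: ammonium alkoxide of 3-{(2S,3R)-1-[2,4-bis(benzyloxy)-6-fluorophenyl]-3-[4-(benzyloxy)phenyl]-3-hydroxy-1-oxopropan-2-yl}-5,7-bis(benzyloxy)-2-(4-methoxyphenyl)-4H-chromen-4-one (SMILES of the neutral alcohol) | COc1ccc(-c2oc3cc(OCc4ccccc4)cc(OCc4ccccc4)c3c(=O)c2[C@H](C(=O)c2c(OCc3ccccc3)cc(OCc3ccccc3)cc2F)[C@@H](O)c2ccc(OCc3ccccc3)cc2)cc1 | intermediate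
10 | (2R,3S)-5,7-bis(benzyloxy)-2-[4-(benzyloxy)phenyl]-3-[5,7-bis(benzyloxy)-2-(4-methoxyphenyl)-4-oxo-4H-chromen-3-yl]-2,3-dihydro-4H-chromen-4-one | COc1ccc(-c2oc3cc(OCc4ccccc4)cc(OCc4ccccc4)c3c(=O)c2[C@@H]2C(=O)c3c(OCc4ccccc4)cc(OCc4ccccc4)cc3O[C@H]2c2ccc(OCc3ccccc3)cc2)cc1 | intermediate
11 | enol silane: (2R,3S)-5,7-bis(benzyloxy)-2-[4-(benzyloxy)phenyl]-3-[(2R)-5,7-bis(benzyloxy)-4-{[diethoxy(methyl)silyl]oxy}-2-(4-methoxyphenyl)-2H-chromen-3-yl]-2,3-dihydro-4H-chromen-4-one (the chromene C2 has the spatial arrangement of C2 in 12; it is R only because C3 here outranks the aryl group) | COc1ccc([C@H]2Oc3cc(OCc4ccccc4)cc(OCc4ccccc4)c3C(O[Si](C)(OCC)OCC)=C2[C@@H]2C(=O)c3c(OCc4ccccc4)cc(OCc4ccccc4)cc3O[C@H]2c2ccc(OCc3ccccc3)cc2)cc1 | intermediate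
12 | (2S,3S,2''R,3''S)-5,7,5'',7'',4'''-pentakis(benzyloxy)-4'-methoxy-3,3''-biflavanone (unit 1 2,3-cis, unit 2 2'',3''-trans) | COc1ccc([C@H]2Oc3cc(OCc4ccccc4)cc(OCc4ccccc4)c3C(=O)[C@H]2[C@@H]2C(=O)c3c(OCc4ccccc4)cc(OCc4ccccc4)cc3O[C@H]2c2ccc(OCc3ccccc3)cc2)cc1 | intermediate
13 | (2S,3S,2''R,3''S)-5,7,5'',7'',4'''-pentahydroxy-4'-methoxy-3,3''-biflavanone, CNP0196568.4 | COc1ccc([C@H]2Oc3cc(O)cc(O)c3C(=O)[C@H]2[C@@H]2C(=O)c3c(O)cc(O)cc3O[C@H]2c2ccc(O)cc2)cc1 | target

**Step count and risks**
Total step count: 8. Longest linear sequence: 6 steps (1 → 2 → 3 → 7 → 10 → 12 → 13; the branch from 4 is equally long).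

Step 6 (proposed new method). What may go wrong: loss of enantiomeric purity and of the trans ratio through base-induced opening of the product at the O1''–C2'' bond and reclosure; dehydration of the aldolate to a chalcone before the ether closes; or an SNAr that is too slow in the ion pair. The fallback uses known chemistry and closes the ring through the other C–O bond. It sets out from 7: Knoevenagel condensation with 8 (piperidine, AcOH, toluene, reflux with removal of water) should give the fluoro-chalcone (E)-1-[2,4-bis(benzyloxy)-6-fluorophenyl]-3-[4-(benzyloxy)phenyl]-2-[5,7-bis(benzyloxy)-2-(4-methoxyphenyl)-4-oxo-4H-chromen-3-yl]prop-2-en-1-one F1. Hydroxy-defluorination of this non-enolisable ortho-fluoro aryl ketone with KOH in DMSO–water should give the corresponding 2'-hydroxychalcone F2. Classical cyclisation (NaOAc, EtOH, reflux) should then give the racemic trans-flavanone, that is 10 together with its (2S,3R)-enantiomer F3. Preparative chromatography on a chiral stationary phase removes F3, and the route is rejoined at 10.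

Step 7. What may go wrong: slow hydride transfer to the tetrasubstituted C2=C3 bond, competing 1,2-hydrosilylation of the C4'' ketone, poor facial selectivity at C2, or epimerisation of C3 after protonation. The fallback replaces catalyst control by substrate control and separation. It sets out from 10: conjugate reduction with LiBH(s-Bu)3 in THF at −78 °C and quenching with AcOH at −78 °C should give the two 2,3-cis diastereomers, 12 and the (2R,3R,2''R,3''S)-isomer of 12 F4. These are separated by chromatography on silica, and the route is rejoined at 12.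

Step 5. What may go wrong: protodeiodination of 6, addition of the enolate or of the base to C2 of the flavone with ring opening, or self-condensation of 3. The fallback reverses the polarity of the coupling. It sets out from 3 and 5: oxidation of 3 with SeO2 in wet dioxane at reflux should give 2-[2,4-bis(benzyloxy)-6-fluorophenyl]-2-oxoacetaldehyde F5. Flavone 5 is lithiated at C3 (LiN(i-Pr)2, THF, −78 °C) and added to the dried glyoxal to give the racemic α-hydroxy ketone 3-{2-[2,4-bis(benzyloxy)-6-fluorophenyl]-1-hydroxy-2-oxoethyl}-5,7-bis(benzyloxy)-2-(4-methoxyphenyl)-4H-chromen-4-one F6. Reductive removal of the α-hydroxyl with SmI2 (THF–MeOH, −78 °C) rejoins the route at 7.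

**Further compounds**
F1 | step 6 | (E)-1-[2,4-bis(benzyloxy)-6-fluorophenyl]-3-[4-(benzyloxy)phenyl]-2-[5,7-bis(benzyloxy)-2-(4-methoxyphenyl)-4-oxo-4H-chromen-3-yl]prop-2-en-1-one | O=C(c1c(F)cc(OCc2ccccc2)cc1OCc1ccccc1)/C(=C/c1ccc(OCc2ccccc2)cc1)c1c(-c2ccc(OC)cc2)oc2cc(OCc3ccccc3)cc(OCc3ccccc3)c2c1=O
F2 | step 6 | (E)-1-[2,4-bis(benzyloxy)-6-hydroxyphenyl]-3-[4-(benzyloxy)phenyl]-2-[5,7-bis(benzyloxy)-2-(4-methoxyphenyl)-4-oxo-4H-chromen-3-yl]prop-2-en-1-one | O=C(c1c(O)cc(OCc2ccccc2)cc1OCc1ccccc1)/C(=C/c1ccc(OCc2ccccc2)cc1)c1c(-c2ccc(OC)cc2)oc2cc(OCc3ccccc3)cc(OCc3ccccc3)c2c1=O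
F3 | step 6 | (2S,3R)-enantiomer of 10 | COc1ccc(-c2oc3cc(OCc4ccccc4)cc(OCc4ccccc4)c3c(=O)c2[C@H]2C(=O)c3c(OCc4ccccc4)cc(OCc4ccccc4)cc3O[C@@H]2c2ccc(OCc3ccccc3)cc2)cc1
F4 | step 7 | (2R,3R,2''R,3''S)-5,7,5'',7'',4'''-pentakis(benzyloxy)-4'-methoxy-3,3''-biflavanone | COc1ccc([C@@H]2Oc3cc(OCc4ccccc4)cc(OCc4ccccc4)c3C(=O)[C@@H]2[C@@H]2C(=O)c3c(OCc4ccccc4)cc(OCc4ccccc4)cc3O[C@H]2c2ccc(OCc3ccccc3)cc2)cc1
F5 | step 5 | 2-[2,4-bis(benzyloxy)-6-fluorophenyl]-2-oxoacetaldehyde | O=CC(=O)c1c(F)cc(OCc2ccccc2)cc1OCc1ccccc1
F6 | step 5 | racemic 3-{2-[2,4-bis(benzyloxy)-6-fluorophenyl]-1-hydroxy-2-oxoethyl}-5,7-bis(benzyloxy)-2-(4-methoxyphenyl)-4H-chromen-4-one | O=C(C(O)c1c(-c2ccc(OC)cc2)oc2cc(OCc3ccccc3)cc(OCc3ccccc3)c2c1=O)c1c(F)cc(OCc2ccccc2)cc1OCc1ccccc1
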